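Start from the constants the runs hand you. In elm, starting material falls to 22.7% in 1.00 min, so its rate reads 1.48 min⁻¹. Elm's target falls more slowly than cedar's, so I read elm's first point as the one closest to what was made.

At that point, 7.5% is target and 69.8% is the rest of the starting material lost. Taken as a ratio, the two give odds of 0.107. Dividing by elm's 0.600 equivalents of first nucleophile gives the capture odds per equivalent, 0.179, a number I assume holds while second nucleophile stays at elm's charge.

This flask has twice elm's first nucleophile, so its odds are 0.215, and the share of lost starting material that becomes target is 17.7%. I take target's loss as pseudo-first-order in first nucleophile, so elm's fall scales to 0.367 min⁻¹ here.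

My ladder for this flask:

| Rung | Time | What stands |
|---|---|---|
| Target reaches the asked level | 0.121 min | starting material 83.6% |
| Lifetime of starting material | 0.674 min | target rising |
| Peak of target | 1.25 min | target 11.2% |
| Lifetime of target | 2.72 min | target falling |
| Longest time | 90 min | 33.0 target lifetimes passed |

all flasks: starting material 20 mM

|  | first nucleophile | second nucleophile | remark | time |
|---|---|---|---|---|
| elm | 12 mM | 40 mM | run made earlier |  |
| cedar | 48 mM | 40 mM | run made earlier |  |
| maple | 24 mM | 80 mM | run made earlier |  |
| flask | 24.0 mM | 40.0 mM |  | 1.5 h |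

| run | time / min | target / % | starting material / % |
|---|---|---|---|
| elm | 1.00 | 7.5 | 22.7 |
| elm | 5.00 | 3.6 | 0 |
| elm | 25.0 | 0 | 0 |
| elm | 120 | 1.0 | 0 |
| cedar | 1.00 | 11.1 | 23.1 |
| cedar | 5.00 | 0.9 | 0 |
| cedar | 25.0 | 0 | 0.6 |
| cedar | 120 | 0.9 | 0.2 |
| maple | 1.00 | 5.3 | 21.0 |
| maple | 5.00 | 0 | 1.4 |
| maple | 25.0 | 0.5 | 0.7 |
| maple | 120 | 0 | 0 |

(readings scatter by 1 percentage point)



- the best time, 1.5 h at the latest, for target, in min
- the amount of target, in percent of the starting material charged, at that time
- the first time at which target reaches 2.9%, in the same percent, in min

The forecast says 1.2 min, 9.5% and 0.2 min, and for the peak it reckons: “A rise at 1.5/min and fall at 0.4/min puts the peak near ln(3.75)/1.1≈1.2 min, at about 9.5%”. My peak time stands beside its time, but my peak is higher and my first time earlier.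

The flask gives 0.947 min, 9.68% and 0.113 min.

    starting material → intermediate (k = 0.0250 s⁻¹)
    first nucleophile + target → over-reaction product (k = 0.580 M⁻¹ s⁻¹)
    first nucleophile + intermediate → target (k = 660 M⁻¹ s⁻¹)
    intermediate → solvolysis product (k = 25.0 s⁻¹)
    second nucleophile + intermediate → other capture product (k = 1000 M⁻¹ s⁻¹)

At the longest time this flask holds target 0% and over-reaction product 19.0%, beside the 17.7% share from the capture odds. Put the same odds on the neighbouring flask with 6.0 mM of first nucleophile, its other charges as here: they give a share of 5.10%, and that flask ends with over-reaction product at 5.62%.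

(The numbers in the tables are simulated for an exercise, noise included.)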